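## The problem

Target 38 is a cadinane seco-lactone. It has a trans-fused decalin: ring A (C1–C6) carries C4=C5 and the C15 hydroxymethyl group, and ring B (C1, C6–C10) carries the exocyclic C10=C14. C7 bears an acrylic acid (C11=C13, C12), and the neighbouring C8 oxygen is esterified by (S)-3,4-dihydroxy-2-methylidenebutanoic acid.

Four contiguous stereocentres lie on ring B (C1, C6, C7, C8, all S) and a fifth (C3′, S) lies in the acyl chain. H-1 and H-6 are trans-diaxial, the C7 arm is equatorial, and the C8 oxygen is axial and cis to the arm.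

Only C6 can be corrected by equilibration, and only while C5 is a ketone. C1 has to come from a reagent. C7 is fixed once its C–C bond exists, because the Michael adduct of a plain ester does not revert and H-7 is not acidic.

A chair-like closure onto a γ-oxygenated enoate is expected to place the C8 oxygen anti to the incoming carbon, which puts arm and oxygen trans. Closing with the C8 configuration of 38 would therefore give the C7 epimer. For this reason C8 is carried in the epimeric (R) form as the control element for C7 and is inverted afterwards.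

The fragile features are:
- C10=C14, which is sensitive to acid and, once C8 is a ketone, to base;
- two α-methylene carbonyl groups;
- the C12 acid next to the C8 ester, which can close to the 8,12-lactone;
- the diol ester, which translactonises to the α-methylene-β-hydroxybutyrolactone under base;
- the allylic alcohol.

The key step is possible because ring A can be read as cyclohex-2-enone with C5 as the carbonyl carbon. Its β-carbon C1 accepts the C10 alkenyl unit, its α-carbon C6 is the nucleophile, and C7 is the β-carbon of a C11–C12 enoate held five atoms away.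

## Retrosynthesis

**38 back to 34 and 32.** The last bonds cut are the protecting groups (38 from 37, 37 from allyl ester 36) and the ester bond O8–C1′ (36 from alcohol 34 and acid 32). The acyl chain is attached late because its diol ester does not tolerate base and its acrylate does not tolerate enolate chemistry. The forward reaction has to acylate an axial hydroxyl without letting it close onto C12, so C12 is held as an allyl ester that zerovalent palladium removes under neutral conditions. Acid 32 comes from ester 28 of the malic acid pool through acrylate 31.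

**34 back to 24.** Hydroxy ester 34 is the opened form of the cis-fused α-methylene lactone 27, and 27 is lactone 24 plus C13. Cutting C11=C13 at the lactone stage is preferred to methylenating an open ester, because the lactone masks O8 and C12 together and lactone enolates take the Mannich route cleanly. The forward reactions are a hydroxide opening with carboxylate alkylation and an α-methylenation.

**24 back to 21.** The lactone bond C12–O8 and the C8–H bond are cut. Lactone 24 arises when ketone 22 is reduced from the equatorial side and the axial alkoxide meets the C12 ester. Ketone 22 comes from the 8α alcohol 21. This is where C8 is inverted. A redox inversion is chosen over an SN2 inversion because the C12 carbonyl group would compete as an internal nucleophile.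

**21 back to 14.** The C4–C15 bond and the C4=C5 alkene are cut. Alcohol 21 goes back through 20 and 19 to enal 18, and 18 is the product of a formylation, O-alkylation and reductive carbonyl transposition (15, 16) of decalone 14. The ketone that served as nucleophile in the key step is thus used a second time to deliver C15, and no further carbon skeleton has to be built.

**14 back to 13 (key disconnection).** The C6–C7 bond is cut, which opens ring B. Precursor 13 is a 3-alkenylcyclohexanone with a tethered (Z)-γ-silyloxy enoate and two stereocentres (C1, C8) remote from each other. The forward reaction must close ring B, set C7 relative to C8 and leave C6 trans. The (Z)-geometry is chosen because 1,3-allylic strain makes the facial bias reliable. The alternative of an (E)-enoate with the C8 configuration of 38 was set aside for the reason given under "The problem".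

**13 back to 9.** The C7=C11 bond is cut: aldehyde 11 and phosphonate 12 give 13 by a Z-selective olefination. Aldehyde 11 comes from alcohol 10, which is freed from the 4-methoxybenzyl ether 9. The olefination is placed after ring A is attached so that no enoate is present during the hydride and rhodium steps.

**9 back to 7 and 8.** The C1–C10 bond is cut. Alkenylboronate 7 and cyclohex-2-en-1-one 8 are joined by a catalytic asymmetric conjugate addition, which sets C1 independently of C8. This is preferred to a cuprate addition, which would give both C1 epimers.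

**7 back to 1 and 3.** Boronate 7 comes from alkyne 5 by Markovnikov hydrometalation. Alkyne 5 is the silyl ether of alcohol 4, and 4 is cut at C9–C10 into epoxide 2 and acetylide 3. Epoxide 2 is the 4-methoxybenzyl ether of (S)-glycidol 1. The enantiomer of glycidol is chosen so that C8 is R in 13.

## Roads not taken

**Alternative 1:** The cut is at C7–C8 together with the lactone bond C12–O8. In the forward direction CrCl2 (divalent chromium) turns a C13 allylic bromide on a preformed ring A into an allylchromium species, which adds through C7 to a C8 aldehyde. The chromium alkoxide then closes onto the C12 ester and gives A1, the cis-fused α-methylene lactone, which is the same compound as 27.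
- Merits: ring B, C7, C8, the C11=C13 methylene and the lactone arise in one step, and the cyclic transition state gives the cis C7/C8 relationship directly. Here it is better than the chosen plan, which needs a relay centre at C8 and steps 14 to 18 to reach the same lactone.
- Weak points: ring A must already carry C1, C6, the C15 oxygen, an aldehyde and an allylic bromide. C6 is allylic there and cannot be corrected. The facial course of the closure relative to C6 rests on a single transition state, and chromium is used in stoichiometric amount.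
- What the chosen plan sets against it: a precursor assembled from 1, 3, 8 and 12 with one catalytic asymmetric step, C6 under thermodynamic control, and C7 and C8 each set by a separate, well-understood element.

**Alternative 2:** The cut removes three bonds of ring A (C1–C6, C2–C3, C4=C5). In the forward direction (S)-diphenylprolinol trimethylsilyl ether catalyses the Michael addition of an aldehyde to a nitrodiene. Cs2CO3 then triggers nitronate addition to a phosphonoacrylate and an intramolecular Horner–Wadsworth–Emmons reaction, giving the cyclohexenecarboxylate A2 in one pot.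
- Merits: organocatalytic enantiocontrol, and ring A is obtained with C4=C5 and C15 (as the ester) already in place. That is better than the chosen plan, which spends steps 10 to 13 on the same features.
- Weak points: nothing of ring B exists in A2. C7 and C8 still have to be made. The nitro group must be removed next to a 1,1-disubstituted alkene, and the isopropenyl methyl group needs allylic functionalisation before ring B can close.
- What the chosen plan sets against it: the harder part of the target, ring B with C6 and C7, is made in its key step, and only functional-group changes remain afterwards.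

**Alternative 3:** The cut is at C1–C6 and C7–C8 (Diels–Alder). In the forward direction a proline-derived B-aryl oxazaborolidine activated by HNTf2 binds the ketone of an (E)-keto enoate, and a (1E,3Z)-1,3-bis(silyloxy)diene adds endo to give cyclohexene A3.
- Merits: all four ring B stereocentres are set in one catalytic enantioselective step. The cis C7/C8 and trans C6/C7 relationships follow from the diene and dienophile geometry. Stereochemically this is more direct than the chosen plan, which has to invert C8.
- Weak points: the highly substituted diene is sensitive and its (3Z) geometry must be secured. After the cycloaddition ring A is still open, the C6 ester has to become C5, the C7 acetyl group has to be homologated to the acrylic acid, and the C10 silyl enol ether has to become the methylene group next to an epimerisable C1.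
- What the chosen plan sets against it: after its key step the whole skeleton except C13 and C15 is in place.

Key step: step 9

Remark: TBS is tert-butyldimethylsilyl. Bicyclic compounds are named on the cadinane skeleton with the numbering of 38 (C11 to C13 the arm on C7, C14 on C10, C15 on C4). β is the face of H-6; H-1 is α and the C7 arm is β in all of them.

Remark: 1, 3, 8, 12 and 28 (the acetonide ester derived from (S)-malic acid) are taken as purchased.

Step 1
Reactants: 1 (S)-glycidol
Product: 2 (R)-2-{[(4-methoxybenzyl)oxy]methyl}oxirane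
Conditions: NaH, 4-MeOC6H4CH2Cl, Bu4NI (cat.), THF/DMF, 0 °C to rt
Reagents that add atoms: 4-methoxybenzyl chloride, COc1ccc(CCl)cc1
Why: Williamson ether synthesis on the primary alkoxide; no bond to the stereocentre is touched (a Payne shift of glycidol only regenerates the same enantiomer) and the label changes from S to R by the priority rules alone.

Step 2
Reactants: 2 (R)-2-{[(4-methoxybenzyl)oxy]methyl}oxirane; 3 lithium acetylide ethylenediamine complex
Product: 4 (R)-1-[(4-methoxybenzyl)oxy]pent-4-yn-2-ol
Conditions: LiC≡CH·H2NCH2CH2NH2, DMSO, 0 °C to rt; aq NH4Cl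
Reagents that add atoms: none
Why: Epoxide alkynylation: SN2 attack of the acetylide at the unsubstituted epoxide carbon forms C9–C10 and leaves the carbinol centre (the future C8) untouched, in the R configuration that is epimeric to the target.

Step 3
Reactants: 4 (R)-1-[(4-methoxybenzyl)oxy]pent-4-yn-2-ol
Product: 5 (R)-tert-butyl({1-[(4-methoxybenzyl)oxy]pent-4-yn-2-yl}oxy)dimethylsilane
Conditions: t-BuMe2SiCl, imidazole, DMF, rt
Reagents that add atoms: tert-butyldimethylsilyl chloride, CC(C)(C)[Si](C)(C)Cl
Why: Silylation of the secondary alcohol; the silyl ether is the group that will sit anti to the incoming enolate in step 9 and it survives steps 4 to 13.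

Step 4
Reactants: 5 (R)-tert-butyl({1-[(4-methoxybenzyl)oxy]pent-4-yn-2-yl}oxy)dimethylsilane
Product: 7 (R)-2-[4-(tert-butyldimethylsilyloxy)-5-(4-methoxybenzyloxy)pent-1-en-2-yl]-4,4,5,5-tetramethyl-1,3,2-dioxaborolane, via alkenylalane 6 (not isolated)
Conditions: NiCl2(Ph2PCH2CH2CH2PPh2) (3 mol %), i-Bu2AlH, THF, 0 to 22 °C; then MeOBpin, 0 to 80 °C
Reagents that add atoms: 2-methoxy-4,4,5,5-tetramethyl-1,3,2-dioxaborolane, COB1OC(C)(C)C(C)(C)O1
Why: Nickel-catalysed Markovnikov hydroalumination of a terminal alkyne puts aluminium on the internal carbon (future C10) and hydrogen on the terminus (future C14); exchange of aluminium for boron with the borate ester gives the 1,1-disubstituted alkenylboronate, and the ethers tolerate the hydride.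

Step 5
Reactants: 7 (R)-2-[4-(tert-butyldimethylsilyloxy)-5-(4-methoxybenzyloxy)pent-1-en-2-yl]-4,4,5,5-tetramethyl-1,3,2-dioxaborolane; 8 cyclohex-2-en-1-one
Product: 9 (S)-3-[(R)-4-(tert-butyldimethylsilyloxy)-5-(4-methoxybenzyloxy)pent-1-en-2-yl]cyclohexan-1-one
Conditions: [RhCl(C2H4)2]2 (3 mol %), (S)-BINAP (7 mol %), KOH (0.5 equiv), dioxane/H2O (10:1), 50 °C
Reagents that add atoms: none
Why: Hayashi–Miyaura asymmetric 1,4-addition: the alkenyl group passes from boron to the (S)-BINAP complex of univalent rhodium, adds to one enantioface of the enone and the rhodium enolate is protonated by water; catalyst control sets C1 as S whatever the remote C8 centre is.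

Step 6
Reactants: 9 (S)-3-[(R)-4-(tert-butyldimethylsilyloxy)-5-(4-methoxybenzyloxy)pent-1-en-2-yl]cyclohexan-1-one
Product: 10 (S)-3-[(R)-4-(tert-butyldimethylsilyloxy)-5-hydroxypent-1-en-2-yl]cyclohexan-1-one
Conditions: DDQ, CH2Cl2/pH 7 buffer (10:1), 0 °C
Reagents that add atoms: none
Why: Oxidative cleavage of the 4-methoxybenzyl ether (benzylic hydride abstraction, then hydrolysis of the oxocarbenium ion); ketone, silyl ether and the 1,1-disubstituted alkene are inert.

Step 7
Reactants: 10 (S)-3-[(R)-4-(tert-butyldimethylsilyloxy)-5-hydroxypent-1-en-2-yl]cyclohexan-1-one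
Product: 11 (R)-2-(tert-butyldimethylsilyloxy)-4-[(S)-3-oxocyclohexyl]pent-4-enal
Conditions: Dess–Martin periodinane, NaHCO3, CH2Cl2, 0 °C to rt
Reagents that add atoms: none
Why: Dess–Martin oxidation of the primary alcohol under buffered, non-enolising conditions; the α-silyloxy aldehyde is used at once so that C8 is not epimerised.

Step 8
Reactants: 11 (R)-2-(tert-butyldimethylsilyloxy)-4-[(S)-3-oxocyclohexyl]pent-4-enal; 12 methyl 2-[bis(2,2,2-trifluoroethoxy)phosphoryl]acetate
Product: 13 methyl (2Z,4R)-4-(tert-butyldimethylsilyloxy)-6-[(1S)-3-oxocyclohexyl]hepta-2,6-dienoate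
Conditions: KN(SiMe3)2, 18-crown-6, THF, −78 °C
Reagents that add atoms: none
Why: Still–Gennari variant of the Horner–Wadsworth–Emmons reaction: the electron-poor phosphonate anion adds to the aldehyde and eliminates fast from the syn adduct, which gives the Z-enoate; the ketone does not react with this stabilised anion and C8 is untouched at −78 °C.

Step 9
Reactants: 13 methyl (2Z,4R)-4-(tert-butyldimethylsilyloxy)-6-[(1S)-3-oxocyclohexyl]hepta-2,6-dienoate
Product: 14 methyl 8α-(TBSO)-5-oxo-13,15-dinorcadin-10(14)-en-12-oate (trans-fused decalone; C7 arm and C8 silyl ether both equatorial)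
Conditions: KOt-Bu (0.2 equiv), t-BuOH/THF (1:1), 0 °C to rt; AcOH
Reagents that add atoms: none
Why: The alkoxide equilibrates the ketone enolates; only the C6 enolate can reach the enoate, and it adds to C7 in a 6-exo-trig closure of ring B (the closest known reaction type is the base-mediated intramolecular Michael addition of a cyclohexanone enolate to a tethered enoate), the ester enolate being protonated by t-BuOH. C7 is fixed in this event, since the adduct of a plain ester does not undergo retro-Michael reaction, and it is therefore placed under the control of C8. 1,3-Allylic strain of the Z-enoate holds H-8 in the plane of the enoate, the tether can deliver C6 only to the face that carries C9, and this face is opposite to the C8 silyl ether (also the Felkin–Anh arrangement). The new C6–C7 bond is thus anti to O8, which makes the C7 arm and the silyl ether trans-diequatorial. With 8R and 1S this is the chair in which the ring A bond at C1 is equatorial as well, so H-7 ends up cis to H-1 as in 38. C6 is the centre under thermodynamic control: it stays enolisable and should settle as the trans-fused, all-equatorial decalone. The step needs the C7 configuration and the direction of cyclisation; the first is secured by the Z-geometry together with the 8R silyl ether, the second by ring size, because the C4 enolate cannot reach C7.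

Step 10
Reactants: 14 methyl 8α-(TBSO)-5-oxo-13,15-dinorcadin-10(14)-en-12-oate
Product: 15 methyl (4(15)Z)-8α-(TBSO)-15-hydroxy-5-oxo-13-norcadina-4(15),10(14)-dien-12-oate (hydroxymethylene ketone)
Conditions: NaH, HCO2Et, EtOH (cat.), THF, 0 °C to rt; 1 M HCl
Reagents that add atoms: ethyl formate, CCOC=O
Why: Crossed Claisen condensation (α-formylation): of the two α-positions only the C4 methylene can end as a stabilised β-keto aldehyde enolate (C6 is a methine) and the ester α-CH2 is far less acidic, so the C4–C15 bond forms selectively; C6 remains enolisable and stays trans.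

Step 11
Reactants: 15 methyl (4(15)Z)-8α-(TBSO)-15-hydroxy-5-oxo-13-norcadina-4(15),10(14)-dien-12-oate
Product: 16 methyl (4(15)E)-8α-(TBSO)-15-isopropoxy-5-oxo-13-norcadina-4(15),10(14)-dien-12-oate
Conditions: 2-iodopropane, K2CO3, acetone, 50 °C
Reagents that add atoms: 2-iodopropane, CC(C)I
Why: O-alkylation of the 1,3-dicarbonyl enolate with a secondary iodide gives the vinylogous ester that sets up the carbonyl transposition; the alkene geometry is of no consequence.

Step 12
Reactants: 16 methyl (4(15)E)-8α-(TBSO)-15-isopropoxy-5-oxo-13-norcadina-4(15),10(14)-dien-12-oate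
Product: 18 methyl 8α-(TBSO)-15-oxo-13-norcadina-4,10(14)-dien-12-oate, via C5 allylic alcohol 17 (not isolated)
Conditions: NaBH4, CeCl3·7H2O, MeOH, 0 °C; then 1 M HCl, THF, 0 °C
Reagents that add atoms: none
Why: Luche 1,2-reduction of the vinylogous ester, then acid hydrolysis of the enol ether with loss of water (reductive 1,3-carbonyl transposition) gives the C4=C5 enal; C5 is no longer a stereocentre and the brief cold acid spares the silyl ether and C10=C14.

Step 13
Reactants: 18 methyl 8α-(TBSO)-15-oxo-13-norcadina-4,10(14)-dien-12-oate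
Product: 19 methyl 8α-(TBSO)-15-hydroxy-13-norcadina-4,10(14)-dien-12-oate
Conditions: NaBH4, CeCl3·7H2O, MeOH, −40 to 0 °C; aq NH4Cl
Reagents that add atoms: none
Why: Luche reduction: 1,2-selective hydride addition to the enal gives the C15 allylic alcohol and leaves the ester alone.

Step 14
Reactants: 19 methyl 8α-(TBSO)-15-hydroxy-13-norcadina-4,10(14)-dien-12-oate
Product: 20 methyl 8α,15-dihydroxy-13-norcadina-4,10(14)-dien-12-oate
Conditions: HF·pyridine, pyridine, THF, 0 °C to rt
Reagents that add atoms: none
Why: Fluoride-mediated desilylation under weakly acidic conditions, chosen so that no alkoxide forms that could close a trans-lactone onto the C12 ester.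

Step 15
Reactants: 20 methyl 8α,15-dihydroxy-13-norcadina-4,10(14)-dien-12-oate
Product: 21 methyl 15-(TBSO)-8α-hydroxy-13-norcadina-4,10(14)-dien-12-oate
Conditions: t-BuMe2SiCl (1.05 equiv), imidazole, CH2Cl2, −20 to 0 °C
Reagents that add atoms: tert-butyldimethylsilyl chloride, CC(C)(C)[Si](C)(C)Cl
Why: Selective silylation: the unhindered primary allylic C15 hydroxyl reacts much faster than the secondary C8 hydroxyl flanked by C7.

Step 16
Reactants: 21 methyl 15-(TBSO)-8α-hydroxy-13-norcadina-4,10(14)-dien-12-oate
Product: 22 methyl 15-(TBSO)-8-oxo-13-norcadina-4,10(14)-dien-12-oate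
Conditions: Dess–Martin periodinane, NaHCO3, CH2Cl2, 0 °C
Reagents that add atoms: none
Why: Dess–Martin oxidation under buffered neutral conditions removes the relay centre at C8 without moving the β,γ double bond C10=C14 into conjugation; C7 is now α to a ketone, but its equatorial arm is already the stable arrangement.

Step 17
Reactants: 22 methyl 15-(TBSO)-8-oxo-13-norcadina-4,10(14)-dien-12-oate
Product: 24 15-(TBSO)-13-norcadina-4,10(14)-dien-12,8β-olide (cis-fused γ-lactone), via hydroxy ester 23 (not isolated)
Conditions: LiBH(s-Bu)3, THF, −78 to 0 °C; aq NH4Cl; pyridinium p-toluenesulfonate (cat.), CH2Cl2, rt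
Reagents that add atoms: none
Why: Ketone reduction with a bulky trialkylborohydride: hydride enters along the equatorial trajectory of the 2-substituted cyclohexanone and gives the axial 8β alkoxide cis to the C7 arm, which then attacks the methyl ester (lactonisation); this sets C8 as S.

Step 18
Reactants: 24 15-(TBSO)-13-norcadina-4,10(14)-dien-12,8β-olide
Product: 27 15-(TBSO)cadina-4,10(14),11(13)-trien-12,8β-olide, via Mannich base 25 (not isolated), via ammonium iodide 26 (not isolated)
Conditions: LiN(i-Pr)2, THF, −78 °C; Me2N=CH2 I, −78 °C to rt; MeI, MeOH, rt; aq NaHCO3, CH2Cl2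
Reagents that add atoms: N,N-dimethylmethyleneiminium iodide (Eschenmoser's salt), C=[N+](C)C.[I-]
Why: α-Methylenation of a lactone: Mannich reaction of the lithium enolate with the iminium salt, N-methylation and base-induced β-elimination of trimethylamine install C13 as the exocyclic methylene; the C11 centre of the intermediates disappears.

Step 19
Reactants: 28 methyl (S)-2-(2,2-dimethyl-1,3-dioxolan-4-yl)acetate
Product: 31 methyl (S)-2-(2,2-dimethyl-1,3-dioxolan-4-yl)prop-2-enoate, via Mannich base 29 (not isolated), via ammonium iodide 30 (not isolated)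
Conditions: LiN(i-Pr)2, THF, −78 °C; Me2N=CH2 I, −78 to −20 °C; MeI, MeOH, rt; aq NaHCO3, CH2Cl2
Reagents that add atoms: N,N-dimethylmethyleneiminium iodide (Eschenmoser's salt), C=[N+](C)C.[I-]
Why: The same Mannich, quaternisation and elimination sequence on an ester enolate; the enolate is kept cold so that the β-oxygen of the dioxolane is not expelled, and the C3′ centre from malic acid is not involved.

Step 20
Reactants: 31 methyl (S)-2-(2,2-dimethyl-1,3-dioxolan-4-yl)prop-2-enoate
Product: 32 (S)-2-(2,2-dimethyl-1,3-dioxolan-4-yl)prop-2-enoic acid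
Conditions: LiOH·H2O, THF/H2O (3:1), 0 °C; 1 M HCl to pH 3, 0 °C
Reagents that add atoms: lithium hydroxide, [Li+].[OH-]
Why: Saponification (acyl substitution by hydroxide); at 0 °C conjugate addition to the α-branched acrylate is slow and the acetonide survives the brief cold acidification.

Step 21
Reactants: 27 15-(TBSO)cadina-4,10(14),11(13)-trien-12,8β-olide
Product: 34 allyl 15-(TBSO)-8β-hydroxycadina-4,10(14),11(13)-trien-12-oate, via lithium carboxylate 33 (not isolated)
Conditions: LiOH·H2O (1.05 equiv), THF/H2O (4:1), 0 °C to rt; evaporate; allyl bromide, DMF, 0 °C to rt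
Reagents that add atoms: lithium hydroxide, [Li+].[OH-]; allyl bromide, C=CCBr
Why: Lactone saponification followed by SN2 O-alkylation of the carboxylate: with one equivalent of hydroxide no alkoxide remains, so the hydroxy ester should not close back, and the allyl ester keeps C12 masked during the acylation.

Step 22
Reactants: 34 allyl 15-(TBSO)-8β-hydroxycadina-4,10(14),11(13)-trien-12-oate; 32 (S)-2-(2,2-dimethyl-1,3-dioxolan-4-yl)prop-2-enoic acid
Product: 36 allyl 15-(TBSO)-8β-{[(S)-2-(2,2-dimethyl-1,3-dioxolan-4-yl)prop-2-enoyl]oxy}cadina-4,10(14),11(13)-trien-12-oate, via mixed anhydride 35 (not isolated)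
Conditions: 2,4,6-Cl3C6H2COCl, Et3N, toluene, rt; then 34, DMAP, toluene, rt
Reagents that add atoms: none
Why: Yamaguchi esterification: the mixed anhydride of 32 passes its acyl group through the acylpyridinium ion to the axial C8 hydroxyl; no stereocentre is involved and the medium is too weakly basic for lactone re-closure.

Step 23
Reactants: 36 allyl 15-(TBSO)-8β-{[(S)-2-(2,2-dimethyl-1,3-dioxolan-4-yl)prop-2-enoyl]oxy}cadina-4,10(14),11(13)-trien-12-oate
Product: 37 15-(TBSO)-8β-{[(S)-2-(2,2-dimethyl-1,3-dioxolan-4-yl)prop-2-enoyl]oxy}cadina-4,10(14),11(13)-trien-12-oic acid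
Conditions: Pd(PPh3)4 (5 mol %), N-methylaniline, THF, rt
Reagents that add atoms: none
Why: Deallylation through a π-allyl complex of zerovalent palladium (Tsuji–Trost allyl transfer) to a weakly nucleophilic amine that does not add to the two acrylates; the neutral conditions leave the C8 ester in place.

Step 24
Reactants: 37 15-(TBSO)-8β-{[(S)-2-(2,2-dimethyl-1,3-dioxolan-4-yl)prop-2-enoyl]oxy}cadina-4,10(14),11(13)-trien-12-oic acid
Product: 38 8β-{[(S)-3,4-dihydroxy-2-methylidenebutanoyl]oxy}-15-hydroxycadina-4,10(14),11(13)-trien-12-oic acid (CNP0460913.1)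
Conditions: AcOH/H2O (4:1), 40 °C
Reagents that add atoms: none
Why: Acid hydrolysis of the acetonide and of the primary allylic silyl ether in one operation; acid is used because the diol ester is stable to acid but translactonises under base, and this acid is too weak to protonate C10=C14.

Compound list

1 | (S)-glycidol | OC[C@H]1CO1 | starting material
2 | (R)-2-{[(4-methoxybenzyl)oxy]methyl}oxirane | COc1ccc(COC[C@H]2CO2)cc1 | intermediate
3 | lithium acetylide ethylenediamine complex | [Li+].[C-]#C.NCCN | starting material
4 | (R)-1-[(4-methoxybenzyl)oxy]pent-4-yn-2-ol | COc1ccc(COC[C@H](O)CC#C)cc1 | intermediate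
5 | (R)-tert-butyl({1-[(4-methoxybenzyl)oxy]pent-4-yn-2-yl}oxy)dimethylsilane | COc1ccc(COC[C@H](O[Si](C)(C)C(C)(C)C)CC#C)cc1 | intermediate
6 | diisobutyl[(R)-4-(tert-butyldimethylsilyloxy)-5-(4-methoxybenzyloxy)pent-1-en-2-yl]alane | CC(C)C[Al](CC(C)C)C(=C)C[C@@H](O[Si](C)(C)C(C)(C)C)COCc1ccc(OC)cc1 | intermediate
7 | (R)-2-[4-(tert-butyldimethylsilyloxy)-5-(4-methoxybenzyloxy)pent-1-en-2-yl]-4,4,5,5-tetramethyl-1,3,2-dioxaborolane | CC1(C)OB(OC1(C)C)C(=C)C[C@@H](O[Si](C)(C)C(C)(C)C)COCc1ccc(OC)cc1 | intermediate
8 | cyclohex-2-en-1-one | O=C1C=CCCC1 | starting material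
9 | (S)-3-[(R)-4-(tert-butyldimethylsilyloxy)-5-(4-methoxybenzyloxy)pent-1-en-2-yl]cyclohexan-1-one | COc1ccc(COC[C@H](O[Si](C)(C)C(C)(C)C)CC(=C)[C@H]2CCCC(=O)C2)cc1 | intermediate
10 | (S)-3-[(R)-4-(tert-butyldimethylsilyloxy)-5-hydroxypent-1-en-2-yl]cyclohexan-1-one | OC[C@H](O[Si](C)(C)C(C)(C)C)CC(=C)[C@H]1CCCC(=O)C1 | intermediate
11 | (R)-2-(tert-butyldimethylsilyloxy)-4-[(S)-3-oxocyclohexyl]pent-4-enal | O=C[C@H](O[Si](C)(C)C(C)(C)C)CC(=C)[C@H]1CCCC(=O)C1 | intermediate
12 | methyl 2-[bis(2,2,2-trifluoroethoxy)phosphoryl]acetate | COC(=O)CP(=O)(OCC(F)(F)F)OCC(F)(F)F | starting material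
13 | methyl (2Z,4R)-4-(tert-butyldimethylsilyloxy)-6-[(1S)-3-oxocyclohexyl]hepta-2,6-dienoate | COC(=O)/C=C\[C@H](O[Si](C)(C)C(C)(C)C)CC(=C)[C@H]1CCCC(=O)C1 | intermediate
14 | methyl 8α-(TBSO)-5-oxo-13,15-dinorcadin-10(14)-en-12-oate | COC(=O)C[C@@H]1[C@H]2C(=O)CCC[C@@H]2C(=C)C[C@H]1O[Si](C)(C)C(C)(C)C | intermediate
15 | methyl (4(15)Z)-8α-(TBSO)-15-hydroxy-5-oxo-13-norcadina-4(15),10(14)-dien-12-oate | COC(=O)C[C@@H]1[C@H]2C(=O)/C(=C\O)CC[C@@H]2C(=C)C[C@H]1O[Si](C)(C)C(C)(C)C | intermediate
16 | methyl (4(15)E)-8α-(TBSO)-15-isopropoxy-5-oxo-13-norcadina-4(15),10(14)-dien-12-oate | COC(=O)C[C@@H]1[C@H]2C(=O)/C(=C/OC(C)C)CC[C@@H]2C(=C)C[C@H]1O[Si](C)(C)C(C)(C)C | intermediate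
17 | methyl 8α-(TBSO)-5-hydroxy-15-isopropoxy-13-norcadina-4(15),10(14)-dien-12-oate (C5 epimers) | COC(=O)C[C@@H]1[C@H]2C(O)/C(=C/OC(C)C)CC[C@@H]2C(=C)C[C@H]1O[Si](C)(C)C(C)(C)C | intermediate
18 | methyl 8α-(TBSO)-15-oxo-13-norcadina-4,10(14)-dien-12-oate | COC(=O)C[C@@H]1[C@H]2C=C(C=O)CC[C@@H]2C(=C)C[C@H]1O[Si](C)(C)C(C)(C)C | intermediate
19 | methyl 8α-(TBSO)-15-hydroxy-13-norcadina-4,10(14)-dien-12-oate | COC(=O)C[C@@H]1[C@H]2C=C(CO)CC[C@@H]2C(=C)C[C@H]1O[Si](C)(C)C(C)(C)C | intermediate
20 | methyl 8α,15-dihydroxy-13-norcadina-4,10(14)-dien-12-oate | COC(=O)C[C@@H]1[C@H]2C=C(CO)CC[C@@H]2C(=C)C[C@H]1O | intermediate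
21 | methyl 15-(TBSO)-8α-hydroxy-13-norcadina-4,10(14)-dien-12-oate | COC(=O)C[C@@H]1[C@H]2C=C(CO[Si](C)(C)C(C)(C)C)CC[C@@H]2C(=C)C[C@H]1O | intermediate
22 | methyl 15-(TBSO)-8-oxo-13-norcadina-4,10(14)-dien-12-oate | COC(=O)C[C@@H]1[C@H]2C=C(CO[Si](C)(C)C(C)(C)C)CC[C@@H]2C(=C)CC1=O | intermediate
23 | methyl 15-(TBSO)-8β-hydroxy-13-norcadina-4,10(14)-dien-12-oate | COC(=O)C[C@@H]1[C@H]2C=C(CO[Si](C)(C)C(C)(C)C)CC[C@@H]2C(=C)C[C@@H]1O | intermediate
24 | 15-(TBSO)-13-norcadina-4,10(14)-dien-12,8β-olide | O=C1C[C@@H]2[C@H]3C=C(CO[Si](C)(C)C(C)(C)C)CC[C@@H]3C(=C)C[C@@H]2O1 | intermediate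
25 | 13-(dimethylamino)-15-(TBSO)cadina-4,10(14)-dien-12,8β-olide (C11 epimers) | CN(C)CC1[C@@H]2[C@H]3C=C(CO[Si](C)(C)C(C)(C)C)CC[C@@H]3C(=C)C[C@@H]2OC1=O | intermediate
26 | 13-(trimethylammonio)-15-(TBSO)cadina-4,10(14)-dien-12,8β-olide iodide | C[N+](C)(C)CC1[C@@H]2[C@H]3C=C(CO[Si](C)(C)C(C)(C)C)CC[C@@H]3C(=C)C[C@@H]2OC1=O.[I-] | intermediate
27 | 15-(TBSO)cadina-4,10(14),11(13)-trien-12,8β-olide | C=C1[C@@H]2[C@H]3C=C(CO[Si](C)(C)C(C)(C)C)CC[C@@H]3C(=C)C[C@@H]2OC1=O | intermediate
28 | methyl (S)-2-(2,2-dimethyl-1,3-dioxolan-4-yl)acetate | COC(=O)C[C@H]1COC(C)(C)O1 | starting material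
29 | methyl 3-(dimethylamino)-2-[(S)-2,2-dimethyl-1,3-dioxolan-4-yl]propanoate (C2 epimers) | COC(=O)C(CN(C)C)[C@H]1COC(C)(C)O1 | intermediate
30 | {2-[(S)-2,2-dimethyl-1,3-dioxolan-4-yl]-3-methoxy-3-oxopropyl}trimethylammonium iodide | COC(=O)C(C[N+](C)(C)C)[C@H]1COC(C)(C)O1.[I-] | intermediate
31 | methyl (S)-2-(2,2-dimethyl-1,3-dioxolan-4-yl)prop-2-enoate | COC(=O)C(=C)[C@H]1COC(C)(C)O1 | intermediate
32 | (S)-2-(2,2-dimethyl-1,3-dioxolan-4-yl)prop-2-enoic acid | OC(=O)C(=C)[C@H]1COC(C)(C)O1 | intermediate
33 | lithium 15-(TBSO)-8β-hydroxycadina-4,10(14),11(13)-trien-12-oate | [Li+].[O-]C(=O)C(=C)[C@@H]1[C@H]2C=C(CO[Si](C)(C)C(C)(C)C)CC[C@@H]2C(=C)C[C@@H]1O | intermediate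
34 | allyl 15-(TBSO)-8β-hydroxycadina-4,10(14),11(13)-trien-12-oate | C=CCOC(=O)C(=C)[C@@H]1[C@H]2C=C(CO[Si](C)(C)C(C)(C)C)CC[C@@H]2C(=C)C[C@@H]1O | intermediate
35 | (S)-2-(2,2-dimethyl-1,3-dioxolan-4-yl)prop-2-enoic 2,4,6-trichlorobenzoic anhydride | O=C(OC(=O)c1c(Cl)cc(Cl)cc1Cl)C(=C)[C@H]1COC(C)(C)O1 | intermediate
36 | allyl 15-(TBSO)-8β-{[(S)-2-(2,2-dimethyl-1,3-dioxolan-4-yl)prop-2-enoyl]oxy}cadina-4,10(14),11(13)-trien-12-oate | C=CCOC(=O)C(=C)[C@@H]1[C@H]2C=C(CO[Si](C)(C)C(C)(C)C)CC[C@@H]2C(=C)C[C@@H]1OC(=O)C(=C)[C@H]3COC(C)(C)O3 | intermediate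
37 | 15-(TBSO)-8β-{[(S)-2-(2,2-dimethyl-1,3-dioxolan-4-yl)prop-2-enoyl]oxy}cadina-4,10(14),11(13)-trien-12-oic acid | OC(=O)C(=C)[C@@H]1[C@H]2C=C(CO[Si](C)(C)C(C)(C)C)CC[C@@H]2C(=C)C[C@@H]1OC(=O)C(=C)[C@H]3COC(C)(C)O3 | intermediate
38 | 8β-{[(S)-3,4-dihydroxy-2-methylidenebutanoyl]oxy}-15-hydroxycadina-4,10(14),11(13)-trien-12-oic acid (CNP0460913.1) | C=C(C(=O)O)[C@@H]1[C@H]2C=C(CO)CC[C@@H]2C(=C)C[C@@H]1OC(=O)C(=C)[C@H](O)CO | target

Total step count: 24. Longest linear sequence: 22 steps (from 1 through steps 1 to 18 and 21 to 24); steps 19 and 20 make acid 32.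

Steps least certain to work

Step 9 (key step). The most likely failure is slow or poorly selective ring closure. The all-equatorial chair asks the C6 enolate to bond from the less favoured face of the ring A half-chair, since the stereoelectronically easier approach would place the ring A bond at C1 axial. Isomerisation of the Z-enoate to the E-enoate, or deprotonation at C8, could then compete and erode the C7 selectivity.

Step 5. Protodeboronation of the hindered 1,1-disubstituted alkenylboronate may outrun transmetalation to rhodium, so that 7 is consumed without C1–C10 bond formation. The fallback sets out from 5. The alkenylalane 6 is used directly in a copper-catalysed asymmetric conjugate addition to 8 (univalent copper thiophene-2-carboxylate, Cu(O2CC4H3S), with a chiral phosphoramidite ligand, Et2O, −30 °C). Protonation of the aluminium enolate comes back to the route at 9. This fallback makes no new compound (F0).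

Step 17 (with step 16). In ketone 22 the C10=C14 double bond is β,γ to the carbonyl group and can migrate into conjugation under the basic hydride. Incomplete facial selectivity would also leave some 8α alcohol. The fallback sets out from 21 and inverts C8 by substitution instead of oxidation and reduction. Saponification (LiOH·H2O, THF/H2O) gives 15-(TBSO)-8α-hydroxy-13-norcadina-4,10(14)-dien-12-oic acid F1. A Mitsunobu lactonisation (PPh3, diisopropyl azodicarboxylate, toluene) displaces the activated C8 oxygen by the carboxylate with inversion and comes back to the route at 24.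

Step 21 (and the acylation that follows). The hydroxy ester 34 may close back to lactone 27 as soon as a trace of alkoxide or DMAP activates it, and hydroxide may add to the α-methylene lactone in a conjugate sense. The fallback sets out from 27 and never passes through a γ-hydroxy ester.
- Reduction with i-Bu2AlH (CH2Cl2, −78 to 0 °C) gives 15-(TBSO)cadina-4,10(14),11(13)-triene-8β,12-diol F2.
- Et3SiCl and imidazole silylate the primary allylic hydroxyl and give 15-(TBSO)-12-(triethylsilyloxy)cadina-4,10(14),11(13)-trien-8β-ol F3.
- Yamaguchi esterification with 32 gives the 8β-ester of F3 with acid 32 F4.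
- HF·pyridine buffered with pyridine removes only the triethylsilyl group and gives the 12-alcohol F5.
- Dess–Martin oxidation gives the 12-aldehyde F6.
- Pinnick oxidation (NaClO2, NaH2PO4, 2-methylbut-2-ene, t-BuOH/H2O) comes back to the route at 37.

Further compounds

F0 | step 5 | none | none
F1 | step 17 | 15-(TBSO)-8α-hydroxy-13-norcadina-4,10(14)-dien-12-oic acid | OC(=O)C[C@@H]1[C@H]2C=C(CO[Si](C)(C)C(C)(C)C)CC[C@@H]2C(=C)C[C@H]1O
F2 | step 21 | 15-(TBSO)cadina-4,10(14),11(13)-triene-8β,12-diol | OCC(=C)[C@@H]1[C@H]2C=C(CO[Si](C)(C)C(C)(C)C)CC[C@@H]2C(=C)C[C@@H]1O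
F3 | step 21 | 15-(TBSO)-12-(triethylsilyloxy)cadina-4,10(14),11(13)-trien-8β-ol | CC[Si](CC)(CC)OCC(=C)[C@@H]1[C@H]2C=C(CO[Si](C)(C)C(C)(C)C)CC[C@@H]2C(=C)C[C@@H]1O
F4 | step 21 | 15-(TBSO)-12-(triethylsilyloxy)cadina-4,10(14),11(13)-trien-8β-yl (S)-2-(2,2-dimethyl-1,3-dioxolan-4-yl)prop-2-enoate | CC[Si](CC)(CC)OCC(=C)[C@@H]1[C@H]2C=C(CO[Si](C)(C)C(C)(C)C)CC[C@@H]2C(=C)C[C@@H]1OC(=O)C(=C)[C@H]3COC(C)(C)O3
F5 | step 21 | 15-(TBSO)-12-hydroxycadina-4,10(14),11(13)-trien-8β-yl (S)-2-(2,2-dimethyl-1,3-dioxolan-4-yl)prop-2-enoate | OCC(=C)[C@@H]1[C@H]2C=C(CO[Si](C)(C)C(C)(C)C)CC[C@@H]2C(=C)C[C@@H]1OC(=O)C(=C)[C@H]3COC(C)(C)O3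
F6 | step 21 | 15-(TBSO)-12-oxocadina-4,10(14),11(13)-trien-8β-yl (S)-2-(2,2-dimethyl-1,3-dioxolan-4-yl)prop-2-enoate | O=CC(=C)[C@@H]1[C@H]2C=C(CO[Si](C)(C)C(C)(C)C)CC[C@@H]2C(=C)C[C@@H]1OC(=O)C(=C)[C@H]3COC(C)(C)O3
A1 | alternative 1 | 15-(TBSO)cadina-4,10(14),11(13)-trien-12,8β-olide (identical with 27) | C=C1[C@@H]2[C@H]3C=C(CO[Si](C)(C)C(C)(C)C)CC[C@@H]3C(=C)C[C@@H]2OC1=O
A2 | alternative 2 | ethyl 3-[(tert-butyldimethylsilyloxy)methyl]-5-nitro-4-(prop-1-en-2-yl)cyclohex-1-ene-1-carboxylate (configuration as in the SMILES) | CC(C)(C)[Si](C)(C)OC[C@H]1C=C(C(=O)OCC)C[C@@H]([N+](=O)[O-])[C@@H]1C(C)=C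
A3 | alternative 3 | methyl 6-acetyl-3,5-bis(tert-butyldimethylsilyloxy)-2-{3-[(4-methoxybenzyloxy)methyl]but-3-en-1-yl}cyclohex-3-ene-1-carboxylate (configuration as in the SMILES) | CC(=O)[C@@H]1[C@@H](C(=O)OC)[C@H](CCC(=C)COCc2ccc(OC)cc2)C(O[Si](C)(C)C(C)(C)C)=C[C@@H]1O[Si](C)(C)C(C)(C)C
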